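Everything rests on treating ring A (the terminal 2,4,6-trihydroxyphenoxy ring) as a ring to be built on the ring B oxygen, not as an arene to be coupled. Its ether carbon C1 with the flanking hydroxylated carbons C2 and C6 is a latent 2-aryloxymalonate, and C3–C4(OH)–C5 is latent 3-oxoglutarate. A single base-mediated (3+3) double C-acylation forms C2–C3 and C5–C6, closes ring A and aromatises it. The precursor is dimethyl malonate bearing the fully O-methylated B–C–D aryloxy group on its central carbon. It arises by SN2 alkylation of a phenol, so the most crowded C–O bond of the target is made at sp3 carbon.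

Key step: step 6

Remarks on the chemistry
- Ring labels: A is the terminal trihydroxyphenoxy ring, B the central ring with two vicinal aryloxy groups, C the ether-bearing ring of the biaryl, and D the terminal trihydroxyphenyl ring. In ring A, C1 is the ether carbon, C2/C6 the flanking C–OH, C3/C5 the C–H, and C4 the para C–OH.
- The target has no stereocentre. The tetra-ortho-substituted C–D axis is not stereogenic because each ring is symmetric about it, so no stereocontrol is needed.
- In names, "BCD" stands for 2-[3,5-dimethoxy-4-(2,4,6-trimethoxyphenyl)phenoxy]-3,5-dimethoxyphenyl.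
- Assumption: the five building blocks used as starting materials are commercial.
- Design choice (a): ring B enters as a 2-bromobenzaldehyde. The formyl group first activates the C–Br bond for ether formation, and Baeyer–Villiger oxidation then turns it into the one free phenol required. No catechol has to be differentiated and no protecting group is used.
- Design choice (b): the C–D phenol comes from sterically governed C–H borylation. This avoids functionalising a 5-halo-1,3-dimethoxybenzene between its methoxy groups, and it avoids a later choice between two carbon–halogen bonds.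
- Design choice (c): dimethyl chloromalonate is used in place of the bromide, which can transfer halogen to an electron-rich phenoxide.
- Design choice (d): the malonate C–H of the precursor is acidic, so under base the precursor rests as its enolate. The key step is therefore run hot with removal of methanol, not in refluxing methanol.

Step 1
Reactants: 1 2,6-dimethoxyphenylboronic acid; 2 2-bromo-1,3,5-trimethoxybenzene
Product: 3 2,2',4,6,6'-pentamethoxybiphenyl
Conditions: Pd(OAc)2 (3 mol%), SPhos (6 mol%), K3PO4 (3 equiv), 1 (1.8 equiv), toluene (trace H2O), 100 °C, argon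
Reagents that add atoms: none
Why: Suzuki–Miyaura coupling with a bulky dialkylbiarylphosphine is the established route to tetra-ortho-substituted biaryls, the four flanking groups here are only methoxy, and an excess of 1 in a nearly anhydrous medium offsets its protodeboronation.

Step 2
Reactants: 3 2,2',4,6,6'-pentamethoxybiphenyl
Product: 5 3,5-dimethoxy-4-(2,4,6-trimethoxyphenyl)phenol, via pinacol boronate 4 (not isolated)
Conditions: [Ir(OMe)(cod)]2 (1.5 mol%), dtbpy (3 mol%), B2pin2 (1.1 equiv), THF, 80 °C; then aq. NaOH, H2O2, 0 °C to rt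
Reagents that add atoms: bis(pinacolato)diboron CC1(C)OB(OC1(C)C)B1OC(C)(C)C(C)(C)O1 (boryl group of 4); hydrogen peroxide OO (phenol oxygen of 5)
Why: Sterically governed iridium-catalysed C–H borylation (Hartwig–Miyaura type) can reach only the ring C hydrogen para to the biaryl bond, the single C–H without an ortho substituent since both ring D hydrogens lie between two methoxy groups, and the standard one-pot peroxide oxidation converts the C–B bond into C–OH.

Step 3
Reactants: 5 3,5-dimethoxy-4-(2,4,6-trimethoxyphenyl)phenol; 6 2-bromo-3,5-dimethoxybenzaldehyde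
Product: 7 2-[3,5-dimethoxy-4-(2,4,6-trimethoxyphenyl)phenoxy]-3,5-dimethoxybenzaldehyde
Conditions: CuI (10 mol%), picolinic acid (20 mol%), K3PO4 (2 equiv), 6 (1.2 equiv), DMSO, 90 °C, argon
Reagents that add atoms: none
Why: In this ligand-accelerated Ullmann diaryl ether synthesis the phenol is unhindered and electron-rich, the ortho-formyl group activates and pre-coordinates the C–Br bond, and the picolinic acid system is the one suited to ortho-flanked partners.

Step 4
Reactants: 7 2-[3,5-dimethoxy-4-(2,4,6-trimethoxyphenyl)phenoxy]-3,5-dimethoxybenzaldehyde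
Product: 9 2-[3,5-dimethoxy-4-(2,4,6-trimethoxyphenyl)phenoxy]-3,5-dimethoxyphenol (BCD-OH), via aryl formate 8 (not isolated)
Conditions: mCPBA (1.5 equiv), CH2Cl2, 0 °C to rt; then K2CO3 (cat.), MeOH, rt
Reagents that add atoms: mCPBA OOC(=O)c1cccc(Cl)c1 (inserted oxygen)
Why: Baeyer–Villiger oxidation of an ortho-aryloxybenzaldehyde proceeds with aryl migration to the formate, which shields the electron-rich ring from the peracid until catalytic base in methanol releases the phenol that will carry ring A.

Step 5
Reactants: 9 BCD-OH; 10 dimethyl 2-chloromalonate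
Product: 11 dimethyl 2-(BCD-oxy)malonate
Conditions: K2CO3 (2 equiv), 10 (1.3 equiv), DMF, 50 °C
Reagents that add atoms: none
Why: Williamson-type SN2 alkylation of a phenoxide by a 2-halomalonate is well precedented for 2-alkoxyphenols, and it forms the hindered A–B ether bond at a doubly activated sp3 carbon.

Step 6
Reactants: 11 dimethyl 2-(BCD-oxy)malonate; 12 dimethyl 3-oxoglutarate
Product: 14 dimethyl 5-(BCD-oxy)-2,4,6-trihydroxybenzene-1,3-dicarboxylate, via open-chain C-acyl oxoglutarate 13 (not isolated)
Conditions: NaOMe (4 equiv), diglyme–toluene, 110–130 °C, MeOH distilled off; 12 (1.5 equiv) added over 6 h; then cold 1 M HCl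
Reagents that add atoms: none
Why: Proposed new method: the sodium enolate of 12 attacks one ester carbonyl of 11, either by addition–elimination on the share of 11 that is not enolised or by capture of the aryloxy(methoxycarbonyl)ketene that the enolate of 11 releases through E1cB loss of methoxide, which forms C2–C3 and gives open-chain 13. The second methylene carbon of 13 then attacks the remaining ester in a Dieckmann closure, 6-(enolendo)-exo-trig, which forms C5–C6 and ring A, and enolisation of the triketone delivers the aromatic phenolate of 14 without creating any stereocentre. The closest known reactions are the hot sodium-enolate condensation of unsubstituted dialkyl malonates with dialkyl 3-oxoglutarates to 2,4,6-trihydroxyisophthalates and the NaOMe condensation of 2-aryloxymalonates with amidines to 5-aryloxypyrimidine-4,6-diols, the latter showing that these malonates serve as 1,3-bis-electrophiles despite their acidic C–H, whereas the combination of an aryloxymalonate with a carbon bis-nucleophile has not been shown. The step needs C- over O-acylation and cross- over self-condensation of 12: O-acyl and pyranone products are reopened by methoxide while aromatisation is irreversible, the alpha-aryloxy group raises the electrophilicity of the esters of 11, and slow addition into excess base keeps 12 dilute and fully enolised so that no free ketone is available for aldol attack. Removal of methanol pulls both acylation equilibria forward.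

Step 7
Reactants: 14 dimethyl 5-(BCD-oxy)-2,4,6-trihydroxybenzene-1,3-dicarboxylate
Product: 16 2-(BCD-oxy)benzene-1,3,5-triol, via dicarboxylic acid 15 (not isolated)
Conditions: NaOH (2 M aq., degassed), MeOH, reflux, argon; then HCl to pH 1, 70 °C
Reagents that add atoms: sodium hydroxide [Na+].[OH-] (carboxyl oxygen of 15, lost again as CO2)
Why: Saponification followed by protodecarboxylation works because 2,4,6-trihydroxybenzoic acids behave as beta-keto acids through their keto tautomers and lose CO2 on gentle heating, while aryl methyl ethers and diaryl ethers are inert to both media.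

Step 8
Reactants: 16 2-(BCD-oxy)benzene-1,3,5-triol
Product: 17 2-{2-[3,5-dihydroxy-4-(2,4,6-trihydroxyphenyl)phenoxy]-3,5-dihydroxyphenoxy}benzene-1,3,5-triol (target)
Conditions: BBr3 (20 equiv), CH2Cl2, −78 °C to rt, argon; then ice-water
Reagents that add atoms: none
Why: Lewis-acid ether cleavage with BBr3 breaks only the seven O–CH3 bonds because the diaryl ethers offer bromide no sp3 carbon, and staying at or below room temperature avoids acid-induced cyclodehydration of the 2,2'-dihydroxybiaryl to a dibenzofuran.

Compound list
1 | 2,6-dimethoxyphenylboronic acid | COc1cccc(OC)c1B(O)O | starting material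
2 | 2-bromo-1,3,5-trimethoxybenzene | COc1cc(OC)c(Br)c(OC)c1 | starting material
3 | 2,2',4,6,6'-pentamethoxybiphenyl | COc1cc(OC)c(-c2c(OC)cccc2OC)c(OC)c1 | intermediate
4 | 2-[3,5-dimethoxy-4-(2,4,6-trimethoxyphenyl)phenyl]-4,4,5,5-tetramethyl-1,3,2-dioxaborolane (not isolated) | COc1cc(OC)c(-c2c(OC)cc(B3OC(C)(C)C(C)(C)O3)cc2OC)c(OC)c1 | intermediate
5 | 3,5-dimethoxy-4-(2,4,6-trimethoxyphenyl)phenol | COc1cc(OC)c(-c2c(OC)cc(O)cc2OC)c(OC)c1 | intermediate
6 | 2-bromo-3,5-dimethoxybenzaldehyde | COc1cc(OC)c(Br)c(C=O)c1 | starting material
7 | 2-[3,5-dimethoxy-4-(2,4,6-trimethoxyphenyl)phenoxy]-3,5-dimethoxybenzaldehyde | COc1cc(OC)c(Oc2cc(OC)c(-c3c(OC)cc(OC)cc3OC)c(OC)c2)c(C=O)c1 | intermediate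
8 | 2-[3,5-dimethoxy-4-(2,4,6-trimethoxyphenyl)phenoxy]-3,5-dimethoxyphenyl formate (not isolated) | COc1cc(OC)c(Oc2cc(OC)c(-c3c(OC)cc(OC)cc3OC)c(OC)c2)c(OC=O)c1 | intermediate
9 | 2-[3,5-dimethoxy-4-(2,4,6-trimethoxyphenyl)phenoxy]-3,5-dimethoxyphenol (BCD-OH) | COc1cc(O)c(Oc2cc(OC)c(-c3c(OC)cc(OC)cc3OC)c(OC)c2)c(OC)c1 | intermediate
10 | dimethyl 2-chloromalonate | COC(=O)C(Cl)C(=O)OC | starting material
11 | dimethyl 2-(BCD-oxy)malonate | COC(=O)C(Oc1cc(OC)cc(OC)c1Oc1cc(OC)c(-c2c(OC)cc(OC)cc2OC)c(OC)c1)C(=O)OC | intermediate
12 | dimethyl 3-oxoglutarate (dimethyl 3-oxopentanedioate) | COC(=O)CC(=O)CC(=O)OC | starting material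
13 | dimethyl 2-[2-(BCD-oxy)-3-methoxy-3-oxopropanoyl]-3-oxopentanedioate (not isolated; enolised, its two sp3 centres are configurationally labile) | COC(=O)CC(=O)C(C(=O)OC)C(=O)C(Oc1cc(OC)cc(OC)c1Oc1cc(OC)c(-c2c(OC)cc(OC)cc2OC)c(OC)c1)C(=O)OC | intermediate
14 | dimethyl 5-(BCD-oxy)-2,4,6-trihydroxybenzene-1,3-dicarboxylate | COC(=O)c1c(O)c(C(=O)OC)c(O)c(Oc2cc(OC)cc(OC)c2Oc2cc(OC)c(-c3c(OC)cc(OC)cc3OC)c(OC)c2)c1O | intermediate
15 | 5-(BCD-oxy)-2,4,6-trihydroxybenzene-1,3-dicarboxylic acid (not isolated) | OC(=O)c1c(O)c(C(=O)O)c(O)c(Oc2cc(OC)cc(OC)c2Oc2cc(OC)c(-c3c(OC)cc(OC)cc3OC)c(OC)c2)c1O | intermediate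
16 | 2-(BCD-oxy)benzene-1,3,5-triol | Oc1cc(O)c(Oc2cc(OC)cc(OC)c2Oc2cc(OC)c(-c3c(OC)cc(OC)cc3OC)c(OC)c2)c(O)c1 | intermediate
17 | 2-{2-[3,5-dihydroxy-4-(2,4,6-trihydroxyphenyl)phenoxy]-3,5-dihydroxyphenoxy}benzene-1,3,5-triol | Oc1cc(O)c(Oc2cc(O)cc(O)c2Oc2cc(O)c(-c3c(O)cc(O)cc3O)c(O)c2)c(O)c1 | target

Total step count: 8. Longest linear sequence: 8 (steps 1 to 8; every other component is purchased).

Steps most likely to fail

Step 6. Both partners may rest as unreactive enolates. The intermolecular C-acylation would then be outrun by aldol-type self-condensation of 12 and by methoxide-induced loss of a methoxycarbonyl group from 11. The fallback sets out from phenol 9 and brings ring A in as an arene by known chemistry. Ullmann coupling (CuI, picolinic acid, K3PO4, DMSO, 100 °C) with commercial 4-bromo-3,5-dimethoxybenzaldehyde, whose para-formyl group activates the flanked C–Br bond, should give 4-(BCD-oxy)-3,5-dimethoxybenzaldehyde F1. Baeyer–Villiger oxidation with mCPBA should give 4-(BCD-oxy)-3,5-dimethoxyphenyl formate F2, and methanolysis should give 4-(BCD-oxy)-3,5-dimethoxyphenol F3. BBr3 cleavage of its nine methyl ethers rejoins the route at target 17.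

Step 3. Copper insertion into a C–Br bond flanked by formyl and methoxy may be slow enough for hydrodebromination of 6 and oxidative decay of the phenolate to take over. The fallback sets out from phenol 5 and replaces metal catalysis by addition–elimination. 3,5-Dimethoxybenzaldehyde is fluorinated ortho to the formyl group with Selectfluor in MeCN to 2-fluoro-3,5-dimethoxybenzaldehyde F4. This undergoes SNAr with the potassium phenoxide of 5 (K2CO3, DMA, 140 °C), the small fluoride and the ortho-formyl group easing attack at the crowded carbon. The route is rejoined at aldehyde 7.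

Step 1. Protodeboronation of 1 may outpace transmetalation onto the crowded arylpalladium bromide. The fallback sets out from bromide 2 and uses a Negishi coupling. Directed ortho-metalation of 1,3-dimethoxybenzene (n-BuLi, THF, 0 °C) gives 2,6-dimethoxyphenyllithium F5, and ZnCl2 converts it into (2,6-dimethoxyphenyl)zinc chloride F6. This is coupled with 2 under Pd2(dba)3/RuPhos in THF at 70 °C, and the route is rejoined at biaryl 3.

Further compounds
F1 | step 6 | 4-(BCD-oxy)-3,5-dimethoxybenzaldehyde | COc1cc(C=O)cc(OC)c1Oc1cc(OC)cc(OC)c1Oc1cc(OC)c(-c2c(OC)cc(OC)cc2OC)c(OC)c1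
F2 | step 6 | 4-(BCD-oxy)-3,5-dimethoxyphenyl formate | COc1cc(OC=O)cc(OC)c1Oc1cc(OC)cc(OC)c1Oc1cc(OC)c(-c2c(OC)cc(OC)cc2OC)c(OC)c1
F3 | step 6 | 4-(BCD-oxy)-3,5-dimethoxyphenol | COc1cc(O)cc(OC)c1Oc1cc(OC)cc(OC)c1Oc1cc(OC)c(-c2c(OC)cc(OC)cc2OC)c(OC)c1
F4 | step 3 | 2-fluoro-3,5-dimethoxybenzaldehyde | COc1cc(OC)c(F)c(C=O)c1
F5 | step 1 | 2,6-dimethoxyphenyllithium | [Li]c1c(OC)cccc1OC
F6 | step 1 | (2,6-dimethoxyphenyl)zinc chloride | Cl[Zn]c1c(OC)cccc1OC
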